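## Retrosynthetic overview
1. The last bond is ArO–CH2, made by a Mitsunobu reaction between the coumarin phenol (isofraxidin) and a (2R,3R)-epoxy diol side chain. No bond at a stereocentre is touched.
2. Isofraxidin comes from dehydrogenation of its 3,4-dihydro form. The lactone ring and the O1–C8a bond come from a Baeyer–Villiger ring expansion (aryl 1,2-shift from C to O) of a 6-oxy-5,7-dimethoxyindan-1-one, which is closed in the same flask from 3-(4-hydroxy-3,5-dimethoxyphenyl)propanoic acid.
3. That acid comes from Cu-catalysed double methoxylation of a dibromophenol, which comes from Heck/hydrogenation of 4-iodophenol with acrylic acid.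
4. The epoxy diol comes from cross-metathesis with 2-methylbut-3-en-2-ol (E-C5=C6), after Sharpless epoxidation (both stereocentres), after Negishi carboalumination/hydroxymethylation of pent-1-en-4-yne (E-C2=C3).
5. Ring order: benzene ring (bought), then the five-membered ketone ring, then expansion to the six-membered lactone, then aromatisation to the pyranone. The oxirane is made in the side branch and joined last.

Assumption: all starting materials named below are taken as catalogue chemicals; the volatile C5 enyne is the least common of them.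

## Route

Step 1
Reactants: 1 4-iodophenol; 2 acrylic acid
Product: 4 3-(4-hydroxyphenyl)propanoic acid, via (E)-4-hydroxycinnamic acid 3 (not isolated)
Conditions: Pd/C (10 wt %, 2 mol % Pd), K2CO3 (3 equiv), H2O, 100 °C; then H2 (1 atm), rt, same flask; HCl work-up
Reagents that add atoms: none
Why: A ligand-free Mizoroki–Heck arylation of acrylate gives the E-cinnamate 3, and the same Pd/C then hydrogenates only the conjugated C=C (one-pot Heck/hydrogenation); no stereocentre is formed.

Step 2
Reactants: 4 3-(4-hydroxyphenyl)propanoic acid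
Product: 5 3-(3,5-dibromo-4-hydroxyphenyl)propanoic acid
Conditions: Br2 (2.05 equiv), AcOH, rt
Reagents that add atoms: bromine, BrBr
Why: Electrophilic aromatic bromination goes to the two free positions ortho to the OH (para is blocked), and limiting Br2 to two equivalents avoids ipso attack and spirolactone formation.

Step 3
Reactants: 5 3-(3,5-dibromo-4-hydroxyphenyl)propanoic acid
Product: 6 3-(4-hydroxy-3,5-dimethoxyphenyl)propanoic acid
Conditions: NaOMe (8 equiv, in MeOH), CuBr (20 mol %), DMF, 115 °C; HCl work-up
Reagents that add atoms: sodium methoxide, [Na+].[O-]C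
Why: Ullmann-type copper-catalysed methoxylation replaces both aryl bromides, the same reaction type that turns 2,6-dibromo-4-alkylphenols into 2,6-dimethoxyphenols, while phenoxide and carboxylate stay inert.

Step 4
Reactants: 6 3-(4-hydroxy-3,5-dimethoxyphenyl)propanoic acid
Product: 10 7-hydroxy-6,8-dimethoxychroman-2-one (3,4-dihydroisofraxidin), via mixed anhydride 7 (not isolated), via indanone trifluoroacetate 8 (not isolated), via lactone trifluoroacetate 9 (not isolated)
Conditions: (CF3CO)2O (6 equiv), CF3CO2H/CH2Cl2 1:4, 0 °C→rt, 3 h; then urea·H2O2 (1.5 equiv), 0 °C, 2 h; aq. NaHCO3 work-up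
Reagents that add atoms: hydrogen peroxide (as its urea adduct), OO; trifluoroacetic anhydride, O=C(OC(=O)C(F)(F)F)C(F)(F)F (its atoms stay only in 7, 8 and 9)
Why: Proposed new method: one reagent, (CF3CO)2O, is meant to drive a ring-closure/ring-expansion domino that amounts to an ortho C–H lactonisation of an unprotected phenolic acid, in that it masks the oxidation-prone phenol as its trifluoroacetate and turns the acid into mixed anhydride 7, whose acylium carbon attacks the ring carbon lying ortho and para to the two OMe groups (intramolecular Friedel–Crafts acylation) to close indanone 8, after which the surplus anhydride makes CF3CO3H from urea·H2O2, the peracid adds to the ketone, and in the Criegee adduct the electron-rich aryl carbon migrates from C to O in preference to CH2, expanding the five-membered ketone to the six-membered lactone 9 and creating the O1–C8a bond (Baeyer–Villiger 1,2-shift), with the aqueous work-up then freeing the phenol; the closest known reaction types are the anhydride-promoted cyclisation of 3-arylpropanoic acids to indan-1-ones and the peracid Baeyer–Villiger oxidation of indan-1-ones to chroman-2-ones, which have not been run as one self-masking domino; no stereocentre is formed.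

Step 5
Reactants: 10 7-hydroxy-6,8-dimethoxychroman-2-one
Product: 11 7-hydroxy-6,8-dimethoxy-2H-chromen-2-one (isofraxidin)
Conditions: DDQ (1.2 equiv), 1,4-dioxane, 60 °C
Reagents that add atoms: none
Why: In this DDQ dehydrogenation, hydride leaves C4, which is benzylic and para to the free 7-OH, and the resulting para-quinone methide loses the acidic C3–H to give the aromatic coumarin.

Step 6
Reactants: 12 pent-1-en-4-yne
Product: 15 (E)-3-methylhexa-2,5-dien-1-ol, via alkenyldimethylalane 13 (not isolated), via lithium alanate 14 (not isolated)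
Conditions: Me3Al (2 equiv), Cp2ZrCl2 (25 mol %), CH2Cl2, 0 °C→rt; n-BuLi, hexane/THF, 0 °C; (CH2O)n, rt; 1 M HCl
Reagents that add atoms: trimethylaluminium, C[Al](C)C; formaldehyde (from paraformaldehyde), C=O; n-butyllithium, [Li]CCCC (its atoms stay only in 14)
Why: Negishi zirconium-catalysed carboalumination adds Me and Al syn across the terminal alkyne only (Me to the inner carbon), which fixes the E trisubstituted alkene, and the alanate is hydroxymethylated by formaldehyde with retention of geometry.

Step 7
Reactants: 15 (E)-3-methylhexa-2,5-dien-1-ol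
Product: 16 [(2R,3R)-3-allyl-3-methyloxiran-2-yl]methanol
Conditions: Ti(OiPr)4 (10 mol %), D-(−)-diisopropyl tartrate (12 mol %), t-BuOOH (2 equiv, anhydrous), 4 Å MS, CH2Cl2, −20 °C
Reagents that add atoms: tert-butyl hydroperoxide, CC(C)(C)OO
Why: In the Sharpless–Katsuki asymmetric epoxidation only the alkene of the Ti-bound allylic alcohol reacts, the D-(−)-tartrate delivers oxygen to the face that gives the (2R,3R)-epoxide (the sense known for geraniol, at least 90 % ee expected), and the E alkene fixes the trans relation of CH2OH and the allyl group, so both stereocentres are set here.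

Step 8
Reactants: 16 [(2R,3R)-3-allyl-3-methyloxiran-2-yl]methanol; 17 2-methylbut-3-en-2-ol (5 equiv)
Product: 18 [(2R,3R)-3-[(E)-4-hydroxy-4-methylpent-2-en-1-yl]-3-methyloxiran-2-yl]methanol
Conditions: second-generation Hoveyda–Grubbs catalyst RuCl2(H2IMes)(=CH-C6H4-2-OiPr) (3 mol %), CH2Cl2, 40 °C
Reagents that add atoms: none
Why: Olefin cross-metathesis of a fast terminal alkene with a hindered tertiary allylic alcohol that hardly homodimerises is selective and gives the E alkene under thermodynamic control, and the oxirane stereocentres are not involved.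

Step 9
Reactants: 11 isofraxidin; 18 [(2R,3R)-3-[(E)-4-hydroxy-4-methylpent-2-en-1-yl]-3-methyloxiran-2-yl]methanol
Product: 19 7-{[(2R,3R)-3-[(E)-4-hydroxy-4-methylpent-2-en-1-yl]-3-methyloxiran-2-yl]methoxy}-6,8-dimethoxy-2H-chromen-2-one (target)
Conditions: PPh3 (1.3 equiv), DIAD (1.3 equiv), THF, 0 °C→rt
Reagents that add atoms: none
Why: In the Mitsunobu etherification only the primary alcohol forms the oxyphosphonium salt (the tertiary one is inert) and the acidic 7-OH displaces it at CH2, so no oxirane C–O bond is broken and (2R,3R) is retained; recrystallising the final ether can raise the ee.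

## Compound list
1 | 4-iodophenol | Oc1ccc(I)cc1 | starting material
2 | acrylic acid | C=CC(=O)O | starting material
3 | (E)-4-hydroxycinnamic acid | OC(=O)/C=C/c1ccc(O)cc1 | intermediate
4 | 3-(4-hydroxyphenyl)propanoic acid | OC(=O)CCc1ccc(O)cc1 | intermediate
5 | 3-(3,5-dibromo-4-hydroxyphenyl)propanoic acid | OC(=O)CCc1cc(Br)c(O)c(Br)c1 | intermediate
6 | 3-(4-hydroxy-3,5-dimethoxyphenyl)propanoic acid | OC(=O)CCc1cc(OC)c(O)c(OC)c1 | intermediate
7 | 3-[3,5-dimethoxy-4-(trifluoroacetoxy)phenyl]propanoic trifluoroacetic anhydride | O=C(CCc1cc(OC)c(OC(=O)C(F)(F)F)c(OC)c1)OC(=O)C(F)(F)F | intermediate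
8 | 6-(trifluoroacetoxy)-5,7-dimethoxyindan-1-one | O=C1CCc2cc(OC)c(OC(=O)C(F)(F)F)c(OC)c12 | intermediate
9 | 7-(trifluoroacetoxy)-6,8-dimethoxychroman-2-one | O=C1CCc2cc(OC)c(OC(=O)C(F)(F)F)c(OC)c2O1 | intermediate
10 | 7-hydroxy-6,8-dimethoxychroman-2-one | O=C1CCc2cc(OC)c(O)c(OC)c2O1 | intermediate
11 | 7-hydroxy-6,8-dimethoxy-2H-chromen-2-one (isofraxidin) | COc1cc2ccc(=O)oc2c(OC)c1O | intermediate
12 | pent-1-en-4-yne | C#CCC=C | starting material
13 | dimethyl[(E)-2-methylpenta-1,4-dien-1-yl]alane (Al cis to CH3) | C[Al](C)/C=C(\C)CC=C | intermediate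
14 | lithium butyl(dimethyl)[(E)-2-methylpenta-1,4-dien-1-yl]alanate | [Li+].CCCC[Al-](C)(C)/C=C(\C)CC=C | intermediate
15 | (E)-3-methylhexa-2,5-dien-1-ol | OC/C=C(\C)CC=C | intermediate
16 | [(2R,3R)-3-allyl-3-methyloxiran-2-yl]methanol | OC[C@H]1O[C@]1(C)CC=C | intermediate
17 | 2-methylbut-3-en-2-ol | C=CC(C)(C)O | starting material
18 | [(2R,3R)-3-[(E)-4-hydroxy-4-methylpent-2-en-1-yl]-3-methyloxiran-2-yl]methanol | OC[C@H]1O[C@]1(C)C/C=C/C(C)(C)O | intermediate
19 | 7-{[(2R,3R)-3-[(E)-4-hydroxy-4-methylpent-2-en-1-yl]-3-methyloxiran-2-yl]methoxy}-6,8-dimethoxy-2H-chromen-2-one | COc1cc2ccc(=O)oc2c(OC)c1OC[C@H]1O[C@]1(C)C/C=C/C(C)(C)O | target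

## Step count and risks
Total steps: 9. Longest linear sequence: 6 (steps 1, 2, 3, 4, 5, 9). The side-chain branch has 3 steps (6, 7, 8) before the union.

**Step 4 (the proposed new domino) is the most likely to fail.**
- Ring closure may be slow on the trifluoroacetate-masked ring.
- CF3CO3H may hydroxylate or demethylate the electron-rich ring.
- An enol trifluoroacetate of 8 may be oxygenated next to the carbonyl.
- The fallback uses known chemistry, sets out from 6 and comes back at 10. The phenol is acetylated (Ac2O, pyridine, aqueous work-up) to 3-(4-acetoxy-3,5-dimethoxyphenyl)propanoic acid F1. The lactone C–O bond is made directly, with no ketone ring, by oxidative C–H lactonisation with the trivalent-iodine reagent PhI(OCOCF3)2 and BF3·OEt2 in CF3CO2H. Here the carboxyl group attacks the position para to OMe and gives 7-acetoxy-6,8-dimethoxychroman-2-one F2. LiOH then cleaves both aryl esters to 3-(2,4-dihydroxy-3,5-dimethoxyphenyl)propanoic acid F3, which closes again on acidification (TsOH, toluene, 80 °C) to 10.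

**Step 6 is the second risk.**
- The 1,4-enyne is volatile.
- Its doubly activated CH2 may be isomerised when n-BuLi is added.
- Hydroxymethylation yields can be moderate.
- The fallback sets out from 12 and comes back at 15. Compound 12 is deprotonated at the alkyne (n-BuLi, THF, −78 °C) and trapped with (CH2O)n to give hex-5-en-2-yn-1-ol F4. Hydroxyl-directed trans-hydroalumination with NaAlH2(OCH2CH2OMe)2 followed by I2 gives (Z)-3-iodohexa-2,5-dien-1-ol F5. Me2CuLi then replaces iodine by methyl with retention, which gives the E alcohol 15.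

**Step 9 is the third risk.**
- The phenol is flanked by two OMe groups, so the Mitsunobu coupling may be slow.
- Separation from the phosphine oxide and hydrazide may cost material.
- The fallback sets out from 18 and comes back at 19. The primary alcohol alone is sulfonylated (TsCl, Et3N, cat. DMAP, CH2Cl2, 0 °C) to [(2R,3R)-3-[(E)-4-hydroxy-4-methylpent-2-en-1-yl]-3-methyloxiran-2-yl]methyl 4-methylbenzenesulfonate F6. The caesium phenoxide of 11 (Cs2CO3, DMF, 40 °C) displaces it at CH2 in an SN2 alkylation to give 19 with the oxirane unchanged.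

## Further compounds
F1 | step 4 | 3-(4-acetoxy-3,5-dimethoxyphenyl)propanoic acid | CC(=O)Oc1c(OC)cc(CCC(=O)O)cc1OC
F2 | step 4 | 7-acetoxy-6,8-dimethoxychroman-2-one | CC(=O)Oc1c(OC)cc2CCC(=O)Oc2c1OC
F3 | step 4 | 3-(2,4-dihydroxy-3,5-dimethoxyphenyl)propanoic acid | OC(=O)CCc1cc(OC)c(O)c(OC)c1O
F4 | step 6 | hex-5-en-2-yn-1-ol | OCC#CCC=C
F5 | step 6 | (Z)-3-iodohexa-2,5-dien-1-ol | OC/C=C(\I)CC=C
F6 | step 9 | [(2R,3R)-3-[(E)-4-hydroxy-4-methylpent-2-en-1-yl]-3-methyloxiran-2-yl]methyl 4-methylbenzenesulfonate | Cc1ccc(cc1)S(=O)(=O)OC[C@H]1O[C@]1(C)C/C=C/C(C)(C)O
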